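Read the gamma run first, and ask of it one thing: how long does X take to double?

| flask | G | E | Q | time |
|---|---|---|---|---|
| gamma | 0.120 M | 0.240 M | 0.00960 M |  |
| eta | 0.0600 M | 0.180 M | 0.00960 M |  |
| delta | 0.120 M | 0.240 M | 0.0290 M |  |
| beta | 0.120 M | 0.480 M | 0.00960 M |  |
| theta | 0.480 M | 0.240 M | 0.00960 M | 42 min |

- gamma run (time / min: [X] / M): 1.7: 0; 3.2: 8 × 10⁻⁴; 6.1: 0.0039; 12: 0.0040; 22: 0.0199; 42: 0.0748
- eta run (time / min: [X] / M): 1.7: 0; 3.2: 0; 6.1: 0.0010; 12: 3 × 10⁻⁴; 22: 0.0097; 42: 0.0208
- delta run (time / min: [X] / M): 1.7: 0; 3.2: 1 × 10⁻⁴; 6.1: 6 × 10⁻⁴; 12: 0.0111; 22: 0.0425; 42: 0.1017
- beta run (time / min: [X] / M): 1.7: 0; 3.2: 0; 6.1: 0.0023; 12: 0.0054; 22: 0.0317; 42: 0.1052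

(scatter of a reading: 0.002 M)

- Overall: G + E -> X, with Q as catalyst.
- Constant volume, constant temperature.
- A reading of a species includes what of it is bound.
- "The second partner" is E.
- An order is taken over about fifteen percent of the charge, up and down.

* order of the initial rate in [G], near the charge of the gamma run, the rate being that where two percent of its G are X (one fixed amount of X, the same in the runs compared)
* order of the initial rate in [Q], near the charge of the gamma run, the rate being that where two percent of its G are X
* the eta run starts with 0.0600 M less of G and of E than the gamma run, and with no X. Compared where both hold the same amount of G, once fifteen percent of what the eta run was charged with has turned into X, is the eta run faster, slower or alike (within a tenth)?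
* X in the theta run at 42 min, as a share of the G charged

Between 22 min and 42 min the gamma run climbs from 16.6% to 62.3% of its G. Take this climb as X feeding itself, at a rate proportional to X, G and E. Then freeze G and E at their mean values in that window, 60.5% of the G charge and 80.3% of the E charge. X now grows exponentially, and the readings give a doubling time, the time X needs to double while G and E stand frozen, of 10.5 min. Carry it to other flasks at this temperature by one rule of this reckoning: with X feeding itself as taken here, the doubling time scales inversely with the product of G and E present.

Now build the theta run from that. Its E charge is half its G charge, so E is the limiting reagent and X stops at 50.0% of G. For a seed, suppose that at 12 min the theta run holds the X that the gamma run reads then, 1.67% of the theta E charge. Reaching half of that E takes 4.91 doublings. Freeze the product at that slow end of the climb, with 75.0% of G and half of E present, and the rule gives 3.39 min per doubling. That leaves 13.4 min before the asked time. In this tail, freeze G and X instead, so that E decays as a pseudo-first-order species with a half-life of 2.54 min. My reckoning then puts X at 49.3% of G.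

The weak link is the seed, since the scatter of a reading is half of the gamma value used. Lower the seed by that scatter, and the answer becomes 48.3%. I commit to that range.

The forecast differs from my reckoning. It gives an order of 0.8 in G and 0.4 in Q, calls the eta run slower, and puts the theta run at 35%: “Depletion and possible saturation suggest X ≈ 0.17 M, about 35%.”

The simulation gives an order of 0.65 in G and 0.45 in Q, finds the eta run slower, and puts the theta run at 49.7%.

    Q + G → QG (1.284 L mol⁻¹ min⁻¹)
    QG + E → Qa (2.742 L mol⁻¹ min⁻¹)
    Qa → X + Q (0.1248 min⁻¹)
    G + E ⇌ GE, settled at all times (3.020 L mol⁻¹)
    G + E + X → 2 X (7.320 L² mol⁻² min⁻¹)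

The theta run holds more X than the forecast, and at 42 min that X stands for 99.4% of its E charge. Without the passing of G + E + X into 2 X, X in the theta run at the asked time is 5.62% of the G charged instead of 49.7%. That is the step the doubling time of 3.39 min describes in the theta run. For the delta run, the rule from the gamma readings gives 10.0 min for X to go from a quarter to half of its G, and the delta run's own times for those two points, 18.1 min and 26.9 min, stand 8.80 min apart.

The readings are simulated on assumed constants; noise was put on by code.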